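## Retrosynthetic overview

1. The C6–C(CH3)2CH=CH2 bond is made last, by a branch-selective Suzuki coupling of prenylboronate 18 with the 6-bromo-7-hydroxycoumarin bis-epoxide.
2. Both oxiranes come from the 3-neryl side chain by two Shi epoxidations of opposite catalyst handedness: 6',7' first (D-ketone), then 2',3' on the Z olefin (L-ketone).
3. The pyranone ring is closed from acid 7 and 5-bromo-2,4-dihydroxybenzaldehyde 10 by a new carbene-catalysed aldol–lactonisation.
4. Key step: the Z-trisubstituted olefin of 7 comes from 3,4-dihydro-2H-pyran by an ionic 1,2-shift of CH3 from copper to C6 with ring opening (1,2-metalate rearrangement), followed by alkylation with 2 and oxidation.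
5. Ring order: dihydropyran opened (step 1), pyranone closed (step 5), 6',7'-oxirane (step 6), 2',3'-oxirane (step 7). Aldehyde 10 comes from resorcinol by formylation and bromination.

Assumption: the SMILES is read as the (2'S,3'R,6'R) isomer (primed locants = C10 side chain), in which the 2',3'-oxirane carries the coumarinylmethyl group and the C4' chain cis, so it derives from a Z (neryl-type) olefin.

## Route

Step 1
Reactants: 1 3,4-dihydro-2H-pyran; 2 5-iodo-2-methylpent-2-ene
Product: 6 (4Z)-5,9-dimethyldeca-4,8-dien-1-ol, via 6-lithio-3,4-dihydro-2H-pyran 3 (not isolated), via lithium methyl(dihydropyranyl)cuprate 4 (not isolated), via alkenylcopper lithium alkoxide 5 (not isolated)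
Conditions: t-BuLi, THF, −78→0 °C; MeCu (from MeLi, CuI), Et2O/Me2S, −40→20 °C; then 2, DMPU, P(OEt)3, 0→20 °C; H2O work-up
Reagents that add atoms: methyllithium, C[Li]
Why: Kocienski-type 1,2-metalate rearrangement: in cuprate 4 the methyl group shifts 1,2 from copper to C6 with inversion at the alkenyl carbon while the ring C–O bond breaks (ionic, not pericyclic), so copper in 5 sits cis to the oxidopropyl chain, and alkylation of the alkenylcopper with retention puts the homoprenyl group cis to that chain (4Z olefin, no stereocentre formed).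

Step 2
Reactants: 6 (4Z)-5,9-dimethyldeca-4,8-dien-1-ol
Product: 7 (4Z)-5,9-dimethyldeca-4,8-dienoic acid
Conditions: TEMPO (20 mol%), PhI(OAc)2 (2.2 equiv), MeCN/H2O 1:1, 20 °C
Reagents that add atoms: water, O
Why: oxoammonium (TEMPO/PhI(OAc)2) oxidation of the primary alcohol through the aldehyde hydrate to the acid, which leaves trisubstituted olefins and their geometry untouched.

Step 3
Reactants: 8 resorcinol (benzene-1,3-diol)
Product: 9 2,4-dihydroxybenzaldehyde
Conditions: POCl3, DMF, MeCN, −15→20 °C; then H2O, 50 °C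
Reagents that add atoms: N,N-dimethylformamide, CN(C)C=O; water, O
Why: Vilsmeier–Haack formylation at C4 of resorcinol (para to one hydroxyl and ortho to the other), followed by hydrolysis of the iminium salt.

Step 4
Reactants: 9 2,4-dihydroxybenzaldehyde
Product: 10 5-bromo-2,4-dihydroxybenzaldehyde
Conditions: Br2 (1.0 equiv), AcOH, 15 °C
Reagents that add atoms: bromine, BrBr
Why: electrophilic aromatic bromination at C5, the position para to the 2-OH and ortho to the 4-OH and not flanked by two substituents.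

Step 5
Reactants: 7 (4Z)-5,9-dimethyldeca-4,8-dienoic acid; 10 5-bromo-2,4-dihydroxybenzaldehyde
Product: 14 6-bromo-3-[(2Z)-3,7-dimethylocta-2,6-dien-1-yl]-2-oxo-2H-chromen-7-yl pivalate, via mixed pivalic anhydride 11 (not isolated), via 4-O-pivaloyl aldehyde 12 (not isolated), via 2-formylaryl ester 13 (not isolated)
Conditions: 7, PivCl (2.1 equiv), Et3N (4 equiv), CH2Cl2, 0 °C; then 10, 0→20 °C; then IMes·HCl (1,3-dimesitylimidazolium chloride, 10 mol%), DBU (20 mol%), 25 °C
Reagents that add atoms: pivaloyl chloride, CC(C)(C)C(=O)Cl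
Why: Proposed new method: carbene-catalysed aldol–lactonisation (a catalytic, room-temperature Perkin-type annulation of an unactivated aliphatic acid) of the in situ 2-formylaryl alkanoate 13, in which the carbene adds to the activated aryl ester and expels the ortho-formyl phenoxide (a leaving group comparable to 4-nitrophenoxide), DBU enolises the acyl azolium, the azolium enolate adds to the aldehyde of the paired phenoxide, the phenoxide closes onto the acyl azolium to give the six-membered lactone and free carbene, and E1cB loss of water gives the coumarin, while pivaloyl chloride both activates 7 and caps the more acidic, unhindered 4-OH; the closest known reaction types are carbene α-activation of aryl alkanoates to azolium enolates for formal [4+2] annulations and the Perkin coumarin condensation.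

Step 6
Reactants: 14 6-bromo-3-[(2Z)-3,7-dimethylocta-2,6-dien-1-yl]-2-oxo-2H-chromen-7-yl pivalate
Product: 15 6-bromo-3-{(2Z)-5-[(2R)-3,3-dimethyloxiran-2-yl]-3-methylpent-2-en-1-yl}-2-oxo-2H-chromen-7-yl pivalate
Conditions: D-fructose-derived Shi ketone (1,2:4,5-di-O-isopropylidene-β-D-erythro-2,3-hexodiulo-2,6-pyranose, 30 mol%), Oxone (2KHSO5·KHSO4·K2SO4, 1.0 equiv KHSO5), K2CO3, Bu4NHSO4, Na2EDTA, MeCN/(MeO)2CH2/H2O, pH 10, 0 °C
Reagents that add atoms: potassium peroxymonosulfate, [K+].OOS(=O)(=O)[O-]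
Why: Shi asymmetric epoxidation through the spiro dioxirane transition state, in which the D-ketone delivers oxygen to the face that gives R at the CH carbon (C6'), and the terminal isopropylidene olefin reacts before the more hindered Z olefin next to the coumarinylmethyl group.

Step 7
Reactants: 15 6-bromo-3-{(2Z)-5-[(2R)-3,3-dimethyloxiran-2-yl]-3-methylpent-2-en-1-yl}-2-oxo-2H-chromen-7-yl pivalate
Product: 16 6-bromo-3-{[(2S,3R)-3-{2-[(2R)-3,3-dimethyloxiran-2-yl]ethyl}-3-methyloxiran-2-yl]methyl}-2-oxo-2H-chromen-7-yl pivalate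
Conditions: L-fructose-derived ent-Shi ketone (40 mol%), Oxone (2KHSO5·KHSO4·K2SO4, 1.5 equiv KHSO5), K2CO3, Bu4NHSO4, Na2EDTA, MeCN/(MeO)2CH2/H2O, pH 10, 0 °C
Reagents that add atoms: potassium peroxymonosulfate, [K+].OOS(=O)(=O)[O-]
Why: Shi epoxidation with the enantiomeric ketone attacks the opposite olefin face under catalyst control and gives S at C2', and the stereospecific syn oxygen transfer to the Z olefin fixes C3' as R (cis-disposed carbon substituents).

Step 8
Reactants: 17 1-chloro-3-methylbut-2-ene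
Product: 18 4,4,5,5-tetramethyl-2-(3-methylbut-2-en-1-yl)-1,3,2-dioxaborolane
Conditions: B2pin2, Pd2(dba)3 (1 mol%), THF, 60 °C
Reagents that add atoms: bis(pinacolato)diboron, CC1(C)OB(OC1(C)C)B1OC(C)(C)C(C)(C)O1
Why: palladium-catalysed allylic borylation through a π-allylpalladium chloride, with boron delivered to the less hindered primary terminus.

Step 9
Reactants: 16 6-bromo-3-{[(2S,3R)-3-{2-[(2R)-3,3-dimethyloxiran-2-yl]ethyl}-3-methyloxiran-2-yl]methyl}-2-oxo-2H-chromen-7-yl pivalate; 18 4,4,5,5-tetramethyl-2-(3-methylbut-2-en-1-yl)-1,3,2-dioxaborolane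
Product: 20 7-hydroxy-6-(2-methylbut-3-en-2-yl)-3-{[(2S,3R)-3-{2-[(2R)-3,3-dimethyloxiran-2-yl]ethyl}-3-methyloxiran-2-yl]methyl}-2H-chromen-2-one, via bromophenol bis-epoxide 19 (not isolated)
Conditions: K2CO3 (0.2 equiv), MeOH, 20 °C; then 18 (2 equiv), Pd(OAc)2 (3 mol%), electron-poor biaryl(diaryl)phosphine of the JackiePhos type (P-aryl = 3,5-(CF3)2C6H3, 6 mol%), K3PO4 (aq), THF, 40 °C
Reagents that add atoms: none
Why: methanolysis of the activated aryl pivalate, then ligand-controlled branch-selective Suzuki–Miyaura allyl–aryl coupling, in which SE2' transmetalation of 18 gives the tertiary σ-allyl palladium aryl and its reductive elimination outruns allyl isomerisation, so the 1,1-dimethylallyl group forms at C6 without touching a stereocentre.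

## Compound list

1 | 3,4-dihydro-2H-pyran | C1=COCCC1 | starting material
2 | 5-iodo-2-methylpent-2-ene | CC(C)=CCCI | starting material
3 | 6-lithio-3,4-dihydro-2H-pyran | [Li]C1=CCCCO1 | intermediate
4 | lithium methyl(3,4-dihydro-2H-pyran-6-yl)cuprate | [Li+].C[Cu-]C1=CCCCO1 | intermediate
5 | lithium (4Z)-5-cupriohex-4-en-1-olate (copper cis to the oxidopropyl chain) | [Li]OCCC/C=C(/C)[Cu] | intermediate
6 | (4Z)-5,9-dimethyldeca-4,8-dien-1-ol | OCCC/C=C(/C)CCC=C(C)C | intermediate
7 | (4Z)-5,9-dimethyldeca-4,8-dienoic acid | OC(=O)CC/C=C(/C)CCC=C(C)C | intermediate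
8 | resorcinol (benzene-1,3-diol) | Oc1cccc(O)c1 | starting material
9 | 2,4-dihydroxybenzaldehyde | O=Cc1ccc(O)cc1O | intermediate
10 | 5-bromo-2,4-dihydroxybenzaldehyde | O=Cc1cc(Br)c(O)cc1O | intermediate
11 | (4Z)-5,9-dimethyldeca-4,8-dienoic 2,2-dimethylpropanoic anhydride | CC(C)(C)C(=O)OC(=O)CC/C=C(/C)CCC=C(C)C | intermediate
12 | 5-bromo-2-hydroxy-4-(pivaloyloxy)benzaldehyde | CC(C)(C)C(=O)Oc1cc(O)c(C=O)cc1Br | intermediate
13 | 4-bromo-2-formyl-5-(pivaloyloxy)phenyl (4Z)-5,9-dimethyldeca-4,8-dienoate | CC(C)(C)C(=O)Oc1cc(OC(=O)CC/C=C(/C)CCC=C(C)C)c(C=O)cc1Br | intermediate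
14 | 6-bromo-3-[(2Z)-3,7-dimethylocta-2,6-dien-1-yl]-2-oxo-2H-chromen-7-yl pivalate | CC(C)(C)C(=O)Oc1cc2oc(=O)c(C/C=C(/C)CCC=C(C)C)cc2cc1Br | intermediate
15 | 6-bromo-3-{(2Z)-5-[(2R)-3,3-dimethyloxiran-2-yl]-3-methylpent-2-en-1-yl}-2-oxo-2H-chromen-7-yl pivalate | CC(C)(C)C(=O)Oc1cc2oc(=O)c(C/C=C(/C)CC[C@H]3OC3(C)C)cc2cc1Br | intermediate
16 | 6-bromo-3-{[(2S,3R)-3-{2-[(2R)-3,3-dimethyloxiran-2-yl]ethyl}-3-methyloxiran-2-yl]methyl}-2-oxo-2H-chromen-7-yl pivalate | CC(C)(C)C(=O)Oc1cc2oc(=O)c(C[C@@H]3O[C@]3(C)CC[C@H]3OC3(C)C)cc2cc1Br | intermediate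
17 | 1-chloro-3-methylbut-2-ene | CC(C)=CCCl | starting material
18 | 4,4,5,5-tetramethyl-2-(3-methylbut-2-en-1-yl)-1,3,2-dioxaborolane | CC(C)=CCB1OC(C)(C)C(C)(C)O1 | intermediate
19 | 6-bromo-7-hydroxy-3-{[(2S,3R)-3-{2-[(2R)-3,3-dimethyloxiran-2-yl]ethyl}-3-methyloxiran-2-yl]methyl}-2H-chromen-2-one | Oc1cc2oc(=O)c(C[C@@H]3O[C@]3(C)CC[C@H]3OC3(C)C)cc2cc1Br | intermediate
20 | 7-hydroxy-6-(2-methylbut-3-en-2-yl)-3-{[(2S,3R)-3-{2-[(2R)-3,3-dimethyloxiran-2-yl]ethyl}-3-methyloxiran-2-yl]methyl}-2H-chromen-2-one | C=CC(C)(C)c1cc2cc(C[C@@H]3O[C@]3(C)CC[C@H]3OC3(C)C)c(=O)oc2cc1O | target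

## Step count and risks

Total step count: 9. Longest linear sequence: 6 (steps 1, 2, 5, 6, 7, 9, or steps 3, 4, 5, 6, 7, 9).

Three steps most likely to fail:

**Step 5 (the proposed new annulation).** The carbene may acylate or condense unproductively, or the enolisation of the unactivated acyl azolium may be too slow. The fallback uses known chemistry, sets out from 7 and 10 and comes back at 14. Acid 7 is dehydrated with DCC to (4Z)-5,9-dimethyldeca-4,8-dienoic anhydride F3. Aldehyde 10 is heated with F3 (2.5 equiv) and K2CO3 at 130 °C in a classical Perkin coumarin condensation, which gives 6-bromo-3-[(2Z)-3,7-dimethylocta-2,6-dien-1-yl]-2-oxo-2H-chromen-7-yl (4Z)-5,9-dimethyldeca-4,8-dienoate F4. Methanolysis (K2CO3, MeOH) frees 6-bromo-3-[(2Z)-3,7-dimethylocta-2,6-dien-1-yl]-7-hydroxy-2H-chromen-2-one F5, and pivaloyl chloride with Et3N converts F5 into 14.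

**Step 1 (alkylation of the alkenylcopper after the 1,2-shift).** Capture of 5 by a primary homoallylic iodide may be sluggish. The fallback sets out from 5 (made from 1 exactly as in step 1) and from 2, and comes back at 6. Intermediate 5 is quenched with iodine, with retention at the alkenyl carbon, and (4Z)-5-iodohex-4-en-1-ol F1 is isolated. Iodide 2 is converted with zinc dust and LiCl into (4-methylpent-3-en-1-yl)zinc iodide F2. F1 and F2 are joined by a Negishi coupling with Pd(PPh3)4 in THF, which proceeds with retention of the olefin geometry and gives 6.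

**Step 9 (branch-selective coupling that builds the quaternary carbon next to the phenoxide).** Linear prenylation or slow coupling is possible on this hindered, electron-rich bromide. The fallback sets out from 19 (isolated after the methanolysis) and comes back at 20. Palladium-catalysed α-arylation of 2-methylpropanal with 19 ([Pd(C3H5)Cl]2, dppf, Cs2CO3, dioxane, 80 °C) gives the α-aryl aldehyde, which rests as the lactol 2-hydroxy-3,3-dimethyl-6-{[(2S,3R)-3-{2-[(2R)-3,3-dimethyloxiran-2-yl]ethyl}-3-methyloxiran-2-yl]methyl}-2,3-dihydro-7H-furo[3,2-g]chromen-7-one F6 (both epimers at the lactol carbon). Wittig methylenation of F6 with excess Ph3P=CH2 (from Ph3PCH3Br and KHMDS, THF, −78→0 °C) opens the lactol and gives 20.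

## Further compounds

F1 | step 1 | (4Z)-5-iodohex-4-en-1-ol | OCCC/C=C(/C)I
F2 | step 1 | (4-methylpent-3-en-1-yl)zinc iodide | CC(C)=CCC[Zn]I
F3 | step 5 | (4Z)-5,9-dimethyldeca-4,8-dienoic anhydride | O=C(CC/C=C(/C)CCC=C(C)C)OC(=O)CC/C=C(/C)CCC=C(C)C
F4 | step 5 | 6-bromo-3-[(2Z)-3,7-dimethylocta-2,6-dien-1-yl]-2-oxo-2H-chromen-7-yl (4Z)-5,9-dimethyldeca-4,8-dienoate | O=C(CC/C=C(/C)CCC=C(C)C)Oc1cc2oc(=O)c(C/C=C(/C)CCC=C(C)C)cc2cc1Br
F5 | step 5 | 6-bromo-3-[(2Z)-3,7-dimethylocta-2,6-dien-1-yl]-7-hydroxy-2H-chromen-2-one | Oc1cc2oc(=O)c(C/C=C(/C)CCC=C(C)C)cc2cc1Br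
F6 | step 9 | 2-hydroxy-3,3-dimethyl-6-{[(2S,3R)-3-{2-[(2R)-3,3-dimethyloxiran-2-yl]ethyl}-3-methyloxiran-2-yl]methyl}-2,3-dihydro-7H-furo[3,2-g]chromen-7-one | O=c1oc2cc3OC(O)C(C)(C)c3cc2cc1C[C@@H]1O[C@]1(C)CC[C@H]1OC1(C)C
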